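I read both flasks at 25 min, and the earlier runs have stopped moving well before that: birch shows 89.2% product at 8.00 min and 89.1% at 20.0 min.

common to all: enzyme 20 µM

| flask | starting material | second substrate | protic impurity | remark | time |
|---|---|---|---|---|---|
| birch | 0.20 M (fed, over 2.0 min) | 0.19 M | 0.011 M | run made earlier; the fed solution adds 0.20 times the starting volume |  |
| maple | 0.20 M (fed, over 2.0 min) | 0.19 M | 0.042 M | run made earlier; the fed solution adds 0.20 times the starting volume |  |
| elm | 0.15 M (fed, over 2.0 min) | 0.19 M | 0.010 M | run made earlier; the fed solution adds 0.20 times the starting volume |  |
| epsilon | 0.20 M (fed, over 2.0 min) | 0.190 M | 0.0100 M | the fed solution adds 0.20 times the starting volume | 25 min |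
| beta | 0.060 M | 0.190 M | 0.0300 M | everything together at the start, the whole solution of starting material included, so that from the start the volume is larger by 0.20 times the starting volume | 25 min |

| run | time / min | product / % | starting material / % |
|---|---|---|---|
| birch | 1.33 | 49.4 | 17.4 |
| birch | 2.00 | 73.9 | 25.3 |
| birch | 3.00 | 86.2 | 13.7 |
| birch | 5.00 | 88.6 | 10.6 |
| birch | 8.00 | 89.2 | 10.5 |
| birch | 12.0 | 89.3 | 9.9 |
| birch | 20.0 | 89.1 | 10.9 |
| maple | 1.33 | 47.1 | 19.2 |
| maple | 2.00 | 67.1 | 33.1 |
| maple | 3.00 | 73.2 | 26.8 |
| maple | 5.00 | 74.3 | 25.6 |
| maple | 8.00 | 73.8 | 26.1 |
| maple | 12.0 | 74.3 | 26.3 |
| maple | 20.0 | 74.4 | 25.9 |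
| elm | 1.33 | 51.7 | 15.1 |
| elm | 2.50 | 91.1 | 8.9 |
| elm | 5.00 | 99.9 | 0 |
| elm | 10.0 | 100.6 | 0 |
| elm | 20.0 | 100.0 | 0 |

(each reading ± 0.3 percentage points)

- in percentages every species weighs as the starting material in it: one spent catalyst counts as two
- for product the crystals are counted in
- charges are per starting volume, the dose included; the dosed solution carries all of it
- as a solid, counted per litre of solution: crystals
- steps thought possible: second substrate + starting complex <-> ternary complex; starting material + starting complex -> spent catalyst; ternary complex -> enzyme + product; crystals <-> product; starting material + enzyme <-> starting complex; second substrate + protic impurity -> quenched reagent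
- percentages count the whole charge, also what has not yet gone in

- the flask that ends with the higher amount of product, in percent of the starting material charged, or "neither" when 2 percentage points or less lies between them (epsilon / beta / neither)
- final product, as a percentage of the starting material charged, in epsilon
- final product, as a percentage of the starting material charged, in beta

I carry one quantity, the reagent ceiling C: second substrate charged minus protic impurity charged, divided by starting material charged, and read as product where it stays under the whole charge. For epsilon, 90.0%.

1. The rule comes from the plateaus. Birch has C = 89.5% and reads 89.3%. Maple has C = 74.0% and reads 74.4%. Elm has C = 120% and reads 100.0%. So I take the impurity to remove second substrate one for one.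

2. First instants: in birch at 1.33 min, 66.5% of the charge has gone in, and product plus starting material read 66.8%. That sum counts what has gone in; product itself lags the feed, for birch reads 49.4% product with 17.4% starting material unreacted. At the same time maple's product trails birch's by 2.3 percentage points.

3. Middle: at the end of the feed birch still holds 25.3% starting material, and by 5.00 min it reads 88.6% product. The gap to maple has reached 15 points by 20.0 min.

4. End of epsilon: second substrate net of the impurity comes to 0.180 M, less than the 0.20 M of starting material, so it is the limiting reagent and I expect 90.0% product.

5. End of beta: C comes to 267%, more than the charge allows, so I expect 100%. Beta starts at 0.0500 M starting material, between birch's 0.0422 M and maple's 0.0552 M at 2.00 min. It needs 3000 turnovers per enzyme, fewer than birch's 8930.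

The forecast says beta, with 89.8% in epsilon and 99.5% in beta, where I have 90.0% and 100%, on the ground that “Plateaus follow the reagent balance”.

The flasks give beta as the higher: epsilon, with C = 90.0%, ends at 90.0%, and beta at >99.9%.

    second substrate + starting complex ⇌ ternary complex (K = 52.8 /M, k = 24100 /M/s)
    starting material + starting complex → spent catalyst (k = 0.167 /M/s)
    ternary complex → enzyme + product (k = 1810 /s)
    crystals ⇌ product, rate k4*(cs4 - [product]) while solid is left; crystals form when [product] > cs4 (solubility = 15.0 mM, k = 1.79 /s)
    starting material + enzyme ⇌ starting complex (K = 3.71 /M, k = 5330 /M/s)
    second substrate + protic impurity → quenched reagent (k = 5.43 /M/s)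

One change that moves the epsilon figure is more protic impurity. A neighbouring flask is epsilon with 0.025 M of protic impurity instead of 0.0100 M. Its ceiling reckons to 82.5%. At 25.0 min its second substrate stands at 0% of its charge, and it ends with 82.5% product and 17.5% starting material.

The earlier runs and the new flask are simulated from invented constants, and the scatter is random.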